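**Retrosynthetic overview**

- The route rests on one feature of the 5,6,7,8-tetrahydrochromen-4-one: the carbinol C5 and the methylene C8 of the carbocycle (ring B) hang on the neighbouring pyranone carbons C4a and C8a. That is the pattern of an ortho-methyl aldehyde photoenol that has taken up a two-carbon dienophile as C6–C7.
- Ring B is closed last, by photoenolization/Diels–Alder reaction of a 3-formyl-2-methyl-4-pyranone with methyl acrylate on a chiral titanium diolate (bonds C5–C6 and C7–C8, C5 set). The C6 ester is then removed by radical decarboxylation.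
- Ring A (the pyranone) is made first, by C-acylation of a β-keto Weinreb amide with a 2-alkynoyl chloride and 6-endo oxa-Michael closure, followed by reduction of the amide to the aldehyde.
- The alkynoyl chloride comes from (Z)-octadec-13-enal by one-carbon alkynylation and carboxylation, so the Z alkene is carried from the start.

Key step: step 6

Assumption: the route is written for the enantiomer of the TADDOL complex (TADDOLate)Ti(Oi-Pr)2 that gives the 5S,6S adduct. The sense of induction on this new diene has to be checked on the first run.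

Remark: compounds 8, 9 and 11 carry pyranone numbering (chain on C6, methyl on C2). From 12 onward chromenone numbering is used (chain on C2, carbinol C5).

**Route**

Step 1
Reactants: 1 (Z)-octadec-13-enal; 2 dimethyl (1-diazo-2-oxopropyl)phosphonate
Product: 3 (Z)-nonadec-14-en-1-yne
Conditions: K2CO3, MeOH, 0 °C → rt
Reagents that add atoms: none
Why: Ohira–Bestmann alkynylation, in which methanolysis of the acetyl group frees the diazomethylphosphonate anion, which olefinates the aldehyde and, after loss of N2 and a 1,2-hydrogen shift, should give the terminal alkyne under conditions too mild to touch the Z alkene.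

Step 2
Reactants: 3 (Z)-nonadec-14-en-1-yne
Product: 4 (Z)-icos-15-en-2-ynoic acid
Conditions: n-BuLi, THF, −78 °C; CO2, −78 °C → rt; aq. HCl
Reagents that add atoms: carbon dioxide, O=C=O
Why: carboxylation of a lithium acetylide, the only acidic C–H being the alkyne terminus.

Step 3
Reactants: 4 (Z)-icos-15-en-2-ynoic acid
Product: 5 (Z)-icos-15-en-2-ynoyl chloride
Conditions: (COCl)2, DMF (cat.), CH2Cl2, 0 °C → rt; concentrate, use crude
Reagents that add atoms: oxalyl chloride, ClC(=O)C(=O)Cl
Why: acid chloride formation through the Vilsmeier-type chloroiminium catalyst, kept cold and stripped quickly so that HCl does not add to the ynoyl unit.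

Step 4
Reactants: 5 (Z)-icos-15-en-2-ynoyl chloride; 6 N-methoxy-N-methyl-3-oxobutanamide
Product: 8 6-[(Z)-heptadec-12-enyl]-N-methoxy-N,2-dimethyl-4-oxo-4H-pyran-3-carboxamide, via triacylmethane ynone 7 (not isolated)
Conditions: MgCl2, pyridine, CH2Cl2, 0 °C → rt; aq. NH4Cl; crude in CH2Cl2, Et3N (cat.), rt
Reagents that add atoms: none
Why: magnesium-enolate C-acylation of the β-keto amide (Rathke conditions) should give 7, whose acetyl enol oxygen then adds 6-endo-dig to the ynone β-carbon (intramolecular oxa-Michael addition), with the aromatic 4-pyranone as the thermodynamic sink.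

Step 5
Reactants: 8 6-[(Z)-heptadec-12-enyl]-N-methoxy-N,2-dimethyl-4-oxo-4H-pyran-3-carboxamide
Product: 9 6-[(Z)-heptadec-12-enyl]-2-methyl-4-oxo-4H-pyran-3-carbaldehyde
Conditions: i-Bu2AlH (1.2 equiv), THF, −78 °C; aq. potassium sodium tartrate (KNaC4H4O6)
Reagents that add atoms: none
Why: Weinreb amide reduction, in which the chelated aluminium adduct holds at −78 °C and releases the aldehyde only on work-up, while the pyranone carbonyl, a doubly vinylogous ester, is far less electrophilic toward one equivalent of hydride.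

Step 6
Reactants: 9 6-[(Z)-heptadec-12-enyl]-2-methyl-4-oxo-4H-pyran-3-carbaldehyde; 10 methyl acrylate
Product: 12 methyl (5S,6S)-2-[(Z)-heptadec-12-enyl]-5-hydroxy-4-oxo-5,6,7,8-tetrahydro-4H-chromene-6-carboxylate, via pyranone photodienol 11 (not isolated)
Conditions: Ti(Oi-Pr)4 (2 equiv), TADDOL (2.2 equiv; diol enantiomer chosen for the 5S,6S adduct), toluene, rt; then 9, methyl acrylate (5 equiv), hν 365 nm (LED), Ar, 0 °C → rt; aq. NaHCO3
Reagents that add atoms: none
Why: Proposed new method: excitation of the formyl n,π* band at 365 nm should move a hydrogen from the C2 methyl to the formyl oxygen through a six-membered transition state and, after bond rotation in the biradical, give dienol 11 with its hydroxyl turned toward the C4 carbonyl, where (TADDOLate)Ti(Oi-Pr)2 can take up the dienol oxygen, close a six-membered chelate with the C4 carbonyl and bind the acrylate carbonyl as well. The closest known reaction type is the enantioselective photoenolization/Diels–Alder reaction of 2-methylbenzaldehydes with enones and enoates mediated by Ti(Oi-Pr)4 and TADDOL-type diols, moved here from a benzene ring to a 4-pyranone, whose re-formation on cycloaddition supplies the driving force. Ring B closes by an intermolecular suprafacial [4+2] cycloaddition in which C7–C8 and C5–C6 are formed together. C5 is fixed by the face of the planar dienol that the chiral diol leaves open to the bound acrylate, and C6 by the endo position of the ester (cis to the hydroxyl), although C6 is erased in step 10. The step needs diene face selectivity and ortho regiochemistry: the first should come from the rigid chelate between the C5 oxygen and the C4 carbonyl, the second from the polarisation of the diene, because the dienol oxygen and the ring oxygen on the methylene-bearing carbon both enlarge the HOMO coefficient at the exocyclic CH2, which therefore bonds to the acrylate β-carbon. The chain methylene on C6 is out of reach of the formyl oxygen, and at 365 nm neither the isolated Z alkene nor the π,π* band of the pyranone is excited.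

Step 7
Reactants: 12 methyl (5S,6S)-2-[(Z)-heptadec-12-enyl]-5-hydroxy-4-oxo-5,6,7,8-tetrahydro-4H-chromene-6-carboxylate
Product: 13 methyl (5S,6S)-5-[(tert-butyldimethylsilyl)oxy]-2-[(Z)-heptadec-12-enyl]-4-oxo-5,6,7,8-tetrahydro-4H-chromene-6-carboxylate
Conditions: TBSOTf, 2,6-lutidine, CH2Cl2, −78 → 0 °C
Reagents that add atoms: tert-butyldimethylsilyl trifluoromethanesulfonate, CC(C)(C)[Si](C)(C)OS(=O)(=O)C(F)(F)F
Why: silyl ether formation with a silyl triflate and a hindered base, which masks the C5 hydroxyl against retro-aldol opening and acylation in the following steps without touching either stereocenter.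

Step 8
Reactants: 13 methyl (5S,6S)-5-[(tert-butyldimethylsilyl)oxy]-2-[(Z)-heptadec-12-enyl]-4-oxo-5,6,7,8-tetrahydro-4H-chromene-6-carboxylate
Product: 14 (5S,6S)-5-[(tert-butyldimethylsilyl)oxy]-2-[(Z)-heptadec-12-enyl]-4-oxo-5,6,7,8-tetrahydro-4H-chromene-6-carboxylic acid
Conditions: Me3SnOH, 1,2-dichloroethane, 80 °C; cold 0.1 M HCl wash
Reagents that add atoms: trimethyltin hydroxide, C[Sn](C)(C)O
Why: methyl ester cleavage with Me3SnOH, a nearly neutral hydroxide source that should hydrolyse the ester without the enolate formation that would expel the C5 silyloxy group or open the pyranone.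

Step 9
Reactants: 14 (5S,6S)-5-[(tert-butyldimethylsilyl)oxy]-2-[(Z)-heptadec-12-enyl]-4-oxo-5,6,7,8-tetrahydro-4H-chromene-6-carboxylic acid
Product: 15 1,3-dioxoisoindolin-2-yl (5S,6S)-5-[(tert-butyldimethylsilyl)oxy]-2-[(Z)-heptadec-12-enyl]-4-oxo-5,6,7,8-tetrahydro-4H-chromene-6-carboxylate
Conditions: N-hydroxyphthalimide, DIC, DMAP (5 mol%), CH2Cl2, 0 °C → rt
Reagents that add atoms: N-hydroxyphthalimide, O=C1c2ccccc2C(=O)N1O
Why: carbodiimide (Steglich-type) esterification to the redox-active ester, where any epimerisation at C6 is of no consequence because that centre is removed next.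

Step 10
Reactants: 15 1,3-dioxoisoindolin-2-yl (5S,6S)-5-[(tert-butyldimethylsilyl)oxy]-2-[(Z)-heptadec-12-enyl]-4-oxo-5,6,7,8-tetrahydro-4H-chromene-6-carboxylate
Product: 16 (5S)-5-[(tert-butyldimethylsilyl)oxy]-2-[(Z)-heptadec-12-enyl]-5,6,7,8-tetrahydro-4H-chromen-4-one
Conditions: Hantzsch ester (1.5 equiv), [Ru(bpy)3](PF6)2 (1 mol%), CH2Cl2, blue LEDs (450 nm), rt
Reagents that add atoms: none
Why: photoredox reductive decarboxylation of an N-acyloxyphthalimide (Okada type), in which single-electron reduction and loss of CO2 give the secondary C6 radical, which takes a hydrogen atom from the Hantzsch ester; no thiol, tin hydride or metal hydride is present to isomerise the Z alkene, and C5 is untouched.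

Step 11
Reactants: 16 (5S)-5-[(tert-butyldimethylsilyl)oxy]-2-[(Z)-heptadec-12-enyl]-5,6,7,8-tetrahydro-4H-chromen-4-one
Product: 17 (5S)-2-[(Z)-heptadec-12-enyl]-5-hydroxy-5,6,7,8-tetrahydro-4H-chromen-4-one
Conditions: HF·pyridine, pyridine, THF, 0 °C → rt
Reagents that add atoms: none
Why: fluoride desilylation under buffered conditions, which cleaves only the Si–O bond, so the C5–O bond and its S configuration are kept.

**Compound list**

1 | (Z)-octadec-13-enal | CCCC/C=C\CCCCCCCCCCCC=O | starting material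
2 | dimethyl (1-diazo-2-oxopropyl)phosphonate | COP(=O)(OC)C(=[N+]=[N-])C(C)=O | starting material
3 | (Z)-nonadec-14-en-1-yne | CCCC/C=C\CCCCCCCCCCCC#C | intermediate
4 | (Z)-icos-15-en-2-ynoic acid | CCCC/C=C\CCCCCCCCCCCC#CC(=O)O | intermediate
5 | (Z)-icos-15-en-2-ynoyl chloride | CCCC/C=C\CCCCCCCCCCCC#CC(=O)Cl | intermediate
6 | N-methoxy-N-methyl-3-oxobutanamide | CC(=O)CC(=O)N(C)OC | starting material
7 | (Z)-2-acetyl-N-methoxy-N-methyl-3-oxodocos-17-en-4-ynamide (triacylmethane ynone, enolised in solution) | CCCC/C=C\CCCCCCCCCCCC#CC(=O)C(C(C)=O)C(=O)N(C)OC | intermediate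
8 | 6-[(Z)-heptadec-12-enyl]-N-methoxy-N,2-dimethyl-4-oxo-4H-pyran-3-carboxamide | CCCC/C=C\CCCCCCCCCCCc1cc(=O)c(C(=O)N(C)OC)c(C)o1 | intermediate
9 | 6-[(Z)-heptadec-12-enyl]-2-methyl-4-oxo-4H-pyran-3-carbaldehyde | CCCC/C=C\CCCCCCCCCCCc1cc(=O)c(C=O)c(C)o1 | intermediate
10 | methyl acrylate | C=CC(=O)OC | starting material
11 | 6-[(Z)-heptadec-12-enyl]-3-(hydroxymethylidene)-2-methylidene-2,3-dihydro-4H-pyran-4-one, hydroxyl on the side of the C4 carbonyl (photodienol) | CCCC/C=C\CCCCCCCCCCCC1=CC(=O)/C(=C\O)C(=C)O1 | intermediate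
12 | methyl (5S,6S)-2-[(Z)-heptadec-12-enyl]-5-hydroxy-4-oxo-5,6,7,8-tetrahydro-4H-chromene-6-carboxylate (hydroxyl and ester cis) | CCCC/C=C\CCCCCCCCCCCc1cc(=O)c2c(o1)CC[C@H](C(=O)OC)[C@@H]2O | intermediate
13 | methyl (5S,6S)-5-[(tert-butyldimethylsilyl)oxy]-2-[(Z)-heptadec-12-enyl]-4-oxo-5,6,7,8-tetrahydro-4H-chromene-6-carboxylate | CCCC/C=C\CCCCCCCCCCCc1cc(=O)c2c(o1)CC[C@H](C(=O)OC)[C@@H]2O[Si](C)(C)C(C)(C)C | intermediate
14 | (5S,6S)-5-[(tert-butyldimethylsilyl)oxy]-2-[(Z)-heptadec-12-enyl]-4-oxo-5,6,7,8-tetrahydro-4H-chromene-6-carboxylic acid | CCCC/C=C\CCCCCCCCCCCc1cc(=O)c2c(o1)CC[C@H](C(=O)O)[C@@H]2O[Si](C)(C)C(C)(C)C | intermediate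
15 | 1,3-dioxoisoindolin-2-yl (5S,6S)-5-[(tert-butyldimethylsilyl)oxy]-2-[(Z)-heptadec-12-enyl]-4-oxo-5,6,7,8-tetrahydro-4H-chromene-6-carboxylate | CCCC/C=C\CCCCCCCCCCCc1cc(=O)c2c(o1)CC[C@H](C(=O)ON1C(=O)c3ccccc3C1=O)[C@@H]2O[Si](C)(C)C(C)(C)C | intermediate
16 | (5S)-5-[(tert-butyldimethylsilyl)oxy]-2-[(Z)-heptadec-12-enyl]-5,6,7,8-tetrahydro-4H-chromen-4-one | CCCC/C=C\CCCCCCCCCCCc1cc(=O)c2c(o1)CCC[C@@H]2O[Si](C)(C)C(C)(C)C | intermediate
17 | (5S)-2-[(Z)-heptadec-12-enyl]-5-hydroxy-5,6,7,8-tetrahydro-4H-chromen-4-one | CCCC/C=C\CCCCCCCCCCCc1cc(=O)c2c(o1)CCC[C@@H]2O | target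

**Step count and risks**

Total steps: 11. Longest linear sequence: 11 steps (from 1 to 17).

Steps most likely to fail:

1. Step 6 (proposed new method). The dienol may return to the aldehyde faster than it is trapped. The chelate on this push-pull diene may be too loose for good facial selectivity. Isopropoxide may also open or reduce the formyl pyranone. Fallback with known chemistry, setting out from 5 and coming back at 17: 5 is esterified with cyclohexane-1,3-dione (Et3N, CH2Cl2, 0 °C) to the enol ester 3-oxocyclohex-1-en-1-yl (Z)-icos-15-en-2-ynoate F1. DMAP (cat.) then shifts the acyl group from oxygen to carbon to give 2-[(Z)-icos-15-en-2-ynoyl]cyclohexane-1,3-dione F2, which should close in the same pot by 6-endo oxa-Michael addition to 2-[(Z)-heptadec-12-enyl]-7,8-dihydro-4H-chromene-4,5(6H)-dione F3. CBS reduction of the C5 ketone with (R)-2-methyl-CBS-oxazaborolidine and catecholborane (toluene, −78 °C), with the pyranone sp2 carbon as the large group, should then give 17 directly. Ring B then comes from the dione and steps 4 to 11 fall away.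

2. Step 5. Hydride may add in conjugate fashion to the pyranone, or the hindered, twisted amide may reduce too slowly and invite over-reduction. Fallback setting out from 5 and coming back at 9: 5 acylates tert-butyl 3-oxobutanoate under the conditions of step 4 to give tert-butyl (Z)-2-acetyl-3-oxodocos-17-en-4-ynoate F4, which cyclises to tert-butyl 6-[(Z)-heptadec-12-enyl]-2-methyl-4-oxo-4H-pyran-3-carboxylate F5. CF3CO2H in CH2Cl2 frees 6-[(Z)-heptadec-12-enyl]-2-methyl-4-oxo-4H-pyran-3-carboxylic acid F6. (COCl)2 with DMF (cat.) gives 6-[(Z)-heptadec-12-enyl]-2-methyl-4-oxo-4H-pyran-3-carbonyl chloride F7, and LiAlH(Ot-Bu)3 (1 equiv, THF, −78 °C) reduces this far more electrophilic acyl chloride to 9.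

3. Step 8. Silanol may be lost across C5–C6, since ionisation at C5 is helped by the ring enol ether, or the hindered ester may cleave too slowly at 80 °C. Fallback setting out from 9 and coming back at 14: step 6 is run with allyl acrylate to give allyl (5S,6S)-2-[(Z)-heptadec-12-enyl]-5-hydroxy-4-oxo-5,6,7,8-tetrahydro-4H-chromene-6-carboxylate F8. This is silylated as in step 7 to allyl (5S,6S)-5-[(tert-butyldimethylsilyl)oxy]-2-[(Z)-heptadec-12-enyl]-4-oxo-5,6,7,8-tetrahydro-4H-chromene-6-carboxylate F9. The allyl group is then removed under neutral conditions with Pd(PPh3)4 and PhSiH3 (CH2Cl2, rt) to give 14.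

**Further compounds**

F1 | step 6 | 3-oxocyclohex-1-en-1-yl (Z)-icos-15-en-2-ynoate | CCCC/C=C\CCCCCCCCCCCC#CC(=O)OC1=CC(=O)CCC1
F2 | step 6 | 2-[(Z)-icos-15-en-2-ynoyl]cyclohexane-1,3-dione | CCCC/C=C\CCCCCCCCCCCC#CC(=O)C1C(=O)CCCC1=O
F3 | step 6 | 2-[(Z)-heptadec-12-enyl]-7,8-dihydro-4H-chromene-4,5(6H)-dione | CCCC/C=C\CCCCCCCCCCCc1cc(=O)c2c(o1)CCCC2=O
F4 | step 5 | tert-butyl (Z)-2-acetyl-3-oxodocos-17-en-4-ynoate | CCCC/C=C\CCCCCCCCCCCC#CC(=O)C(C(C)=O)C(=O)OC(C)(C)C
F5 | step 5 | tert-butyl 6-[(Z)-heptadec-12-enyl]-2-methyl-4-oxo-4H-pyran-3-carboxylate | CCCC/C=C\CCCCCCCCCCCc1cc(=O)c(C(=O)OC(C)(C)C)c(C)o1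
F6 | step 5 | 6-[(Z)-heptadec-12-enyl]-2-methyl-4-oxo-4H-pyran-3-carboxylic acid | CCCC/C=C\CCCCCCCCCCCc1cc(=O)c(C(=O)O)c(C)o1
F7 | step 5 | 6-[(Z)-heptadec-12-enyl]-2-methyl-4-oxo-4H-pyran-3-carbonyl chloride | CCCC/C=C\CCCCCCCCCCCc1cc(=O)c(C(=O)Cl)c(C)o1
F8 | step 8 | allyl (5S,6S)-2-[(Z)-heptadec-12-enyl]-5-hydroxy-4-oxo-5,6,7,8-tetrahydro-4H-chromene-6-carboxylate | CCCC/C=C\CCCCCCCCCCCc1cc(=O)c2c(o1)CC[C@H](C(=O)OCC=C)[C@@H]2O
F9 | step 8 | allyl (5S,6S)-5-[(tert-butyldimethylsilyl)oxy]-2-[(Z)-heptadec-12-enyl]-4-oxo-5,6,7,8-tetrahydro-4H-chromene-6-carboxylate | CCCC/C=C\CCCCCCCCCCCc1cc(=O)c2c(o1)CC[C@H](C(=O)OCC=C)[C@@H]2O[Si](C)(C)C(C)(C)C
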